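## Retrosynthetic overview

1. The glyceride is made last: target 25 ⇒ diketo acid 21 + (R)-benzyl glycidyl ether 22 (ester by epoxide opening, then O-acetylation, then loss of the O-benzyl group).
2. The cyclohexane, the only ring of the target, is closed in step 11 at the bond between the quaternary ring carbon (bearing CH3 and the side-chain C=O) and the ring CH2 next to it: hydride adds to an α-methylene ketone and the enolate so formed displaces a primary bromide (6-exo-tet).
3. Feature that allows this: the quaternary ring carbon is the α-carbon of the ring-bound ketone, so its CH3 can be carried as =CH2 (one defined enolate, no base); the neighbouring ring CH, which carries the 3-oxobutyl arm, steers the new centre by allylic strain; the ring CH2 is the end of a three-carbon arm on the CMe2 carbon.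
4. The two ketone carbons are 1,6-related through that CH–C bond, the mark of an opened cyclohexene: (S)-limonene supplies the ring CH, the future quaternary carbon, both carbonyl carbons and the whole oxobutyl arm (ozonolysis), and its isopropenyl group becomes CMe2 plus the three-carbon arm (HAT–Giese reaction with acrolein).
5. The C6 side chain comes from (R)-citronellic acid as an alkylzinc; ring order: limonene ring opened (step 3), temporary dioxolane on (step 9) and off (step 12), target cyclohexane formed in step 11.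

Key step: step 11

Assumption: (S)-(−)-limonene, (R)-(+)-citronellic acid and (R)-benzyl glycidyl ether are bought in high enantiomeric purity; stereocentres that are erased later (carbinol carbon of 16 and 17, α-carbon of 7) are carried as mixtures.

## Route

Step 1
Reactants: 1 (S)-(−)-limonene
Product: 3 4-methyl-4-[(1S)-4-methylcyclohex-3-en-1-yl]pentan-1-ol, via Giese aldehyde 2 (not isolated)
Conditions: acrolein (excess), Fe(acac)3 (cat.), PhSiH3, EtOH, 60 °C; then NaBH4, 0 °C
Reagents that add atoms: acrolein (C=CC=O)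
Why: Iron hydride hydrogen-atom transfer (Mukaiyama-type) should go to the unhindered CH2 of the isopropenyl group faster than to the trisubstituted ring alkene, the tertiary radical adds to acrolein (Giese reaction) to build the CMe2 carbon, and NaBH4 reduces the new aldehyde in the same flask; no stereocentre is formed.

Step 2
Reactants: 3 4-methyl-4-[(1S)-4-methylcyclohex-3-en-1-yl]pentan-1-ol
Product: 4 (4S)-4-(5-bromo-2-methylpentan-2-yl)-1-methylcyclohex-1-ene
Conditions: CBr4, PPh3, imidazole, CH2Cl2, 0 °C
Reagents that add atoms: carbon tetrabromide (BrC(Br)(Br)Br)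
Why: Appel bromination of the primary alcohol (SN2 on the alkoxyphosphonium ion) leaves the ring alkene untouched.

Step 3
Reactants: 4 (4S)-4-(5-bromo-2-methylpentan-2-yl)-1-methylcyclohex-1-ene
Product: 6 (3S)-3-(5-bromo-2-methylpentan-2-yl)-6-oxoheptanal, via ozonide 5 (not isolated)
Conditions: O3, CH2Cl2, −78 °C; then Me2S, −78 → 25 °C
Reagents that add atoms: ozone ([O-][O+]=O)
Why: Criegee ozonolysis of the only alkene left, with reductive work-up, should give the methyl ketone and the aldehyde at the oxidation levels the target needs; bromide and stereocentre are inert.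

Step 4
Reactants: 6 (3S)-3-(5-bromo-2-methylpentan-2-yl)-6-oxoheptanal
Product: 8 (3R)-3-(5-bromo-2-methylpentan-2-yl)-2-methylidene-6-oxoheptanal, via Mannich base 7 (not isolated)
Conditions: Me2N=CH2+ I− (Eschenmoser's salt, excess), Et3N, CH2Cl2, 25 °C
Reagents that add atoms: N,N-dimethylmethyleneiminium iodide (C[N+](C)=C.[I-])
Why: Mannich reaction of the fast-enolising aldehyde with the iminium ion and loss of dimethylamine (Eschenmoser methylenation) should give the 2-substituted acrolein, the iminium ion being a far better electrophile than the methyl ketone so that the intramolecular aldol stays in the background.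

Step 5
Reactants: 9 (R)-(+)-citronellic acid
Product: 10 tert-butyl (3R)-3,7-dimethyloct-6-enoate
Conditions: tert-butyl 2,2,2-trichloroacetimidate, CH2Cl2/cyclohexane, 25 °C
Reagents that add atoms: tert-butyl 2,2,2-trichloroacetimidate (CC(C)(C)OC(=N)C(Cl)(Cl)Cl)
Why: The carboxylic acid protonates the imidate and is O-alkylated by the tert-butyl cation equivalent under conditions too mild to touch the trisubstituted alkene.

Step 6
Reactants: 10 tert-butyl (3R)-3,7-dimethyloct-6-enoate
Product: 12 (4R)-6-tert-butoxy-4-methyl-6-oxohexanoic acid, via aldehyde ester 11 (not isolated)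
Conditions: RuCl3 (cat.), NaIO4, EtOAc/MeCN/H2O, 25 °C
Reagents that add atoms: sodium periodate ([Na+].[O-]I(=O)(=O)=O); water (O)
Why: RuO4 generated in situ should cleave the trisubstituted alkene and oxidise the aldehyde formed to the acid, with acetone lost and the tert-butyl ester and stereocentre untouched.

Step 7
Reactants: 12 (4R)-6-tert-butoxy-4-methyl-6-oxohexanoic acid
Product: 14 tert-butyl (3S)-5-iodo-3-methylpentanoate, via acyl hypoiodite 13 (not isolated)
Conditions: PhI(OAc)2, I2, CH2Cl2, visible light, reflux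
Reagents that add atoms: iodine (II)
Why: Hunsdiecker-type iododecarboxylation: photolysis of the acyl hypoiodite gives the primary alkyl radical after loss of CO2, and iodine traps it; the stereocentre is remote from the radical (the descriptor changes only through priorities).

Step 8
Reactants: 14 tert-butyl (3S)-5-iodo-3-methylpentanoate; 8 (3R)-3-(5-bromo-2-methylpentan-2-yl)-2-methylidene-6-oxoheptanal
Product: 16 tert-butyl (3R,8R)-8-(5-bromo-2-methylpentan-2-yl)-6-hydroxy-3-methyl-7-methylidene-11-oxododecanoate (mixture at C-6), via alkylzinc iodide 15 (not isolated)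
Conditions: 14, Zn dust, LiCl, THF, 40 °C; then 8, MgCl2, THF, 0 → 25 °C
Reagents that add atoms: none
Why: LiCl-assisted zinc insertion into the primary C–I bond tolerates the ester, and MgCl2-activated 1,2-addition of the alkylzinc should take the aldehyde in preference to the methyl ketone and the alkyl bromide; the new carbinol centre is oxidised in step 10.

Step 9
Reactants: 16 tert-butyl (3R,8R)-8-(5-bromo-2-methylpentan-2-yl)-6-hydroxy-3-methyl-7-methylidene-11-oxododecanoate
Product: 17 tert-butyl (3R,8R)-12-bromo-6-hydroxy-3,9,9-trimethyl-7-methylidene-8-[2-(2-methyl-1,3-dioxolan-2-yl)ethyl]dodecanoate (mixture at C-6)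
Conditions: ethylene glycol, PPTS (cat.), benzene, reflux (Dean–Stark)
Reagents that add atoms: ethane-1,2-diol (OCCO)
Why: At this stage the methyl ketone is the only carbonyl that can be ketalised, and the mild acid should leave the allylic alcohol, the tert-butyl ester and the bromide alone.

Step 10
Reactants: 17 tert-butyl (3R,8R)-12-bromo-6-hydroxy-3,9,9-trimethyl-7-methylidene-8-[2-(2-methyl-1,3-dioxolan-2-yl)ethyl]dodecanoate
Product: 18 tert-butyl (3R,8R)-12-bromo-3,9,9-trimethyl-7-methylidene-8-[2-(2-methyl-1,3-dioxolan-2-yl)ethyl]-6-oxododecanoate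
Conditions: Dess–Martin periodinane, NaHCO3, CH2Cl2, 0 → 25 °C
Reagents that add atoms: none
Why: Buffered Dess–Martin oxidation of the allylic alcohol should give the α-methylene ketone without moving the double bond or opening the ketal.

Step 11
Reactants: 18 tert-butyl (3R,8R)-12-bromo-3,9,9-trimethyl-7-methylidene-8-[2-(2-methyl-1,3-dioxolan-2-yl)ethyl]-6-oxododecanoate
Product: 20 tert-butyl (3R)-3-methyl-6-oxo-6-{(1R,2R)-1,3,3-trimethyl-2-[2-(2-methyl-1,3-dioxolan-2-yl)ethyl]cyclohexyl}hexanoate, via lithium enolate 19 (not isolated)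
Conditions: LiBH(s-Bu)3 (slight excess), THF, −78 °C; then DMPU, −78 → 25 °C
Reagents that add atoms: none
Why: Conjugate addition of hydride to the terminal carbon of the α-methylene ketone makes the ring methyl group and gives, regiospecifically, the fully substituted lithium enolate 19, whose α-carbon displaces the primary bromide (SN2) once DMPU is added and the mixture is warmed. The closest known reaction type is the trialkylborohydride reductive alkylation of enones (conjugate reduction followed by enolate alkylation), used here intramolecularly. The cyclohexane closes in the 6-exo-tet mode with the enolate double bond outside the forming ring. The new quaternary stereocentre is controlled by the neighbouring CH stereocentre through allylic 1,3-strain: its C–H bond lies in the enolate plane, the CMe2 arm and the ketal arm sit on opposite faces, and the bromide tethered through CMe2 can reach only its own face in a chair-like transition state that places the ketal arm and the acyl carbon equatorial and the new methyl axial, which is the (1R,2R) trans arrangement of the target. The step needs C-alkylation at the substituted α-carbon and no enolate on the CH2 side: the enolate is made without base or proton source, and O-alkylation or attack from the other α-carbon would need eight-membered rings. Chemoselectivity rests on 1,4-reduction of a β-unsubstituted enone being much faster at −78 °C than attack on the tert-butyl ester, the ketal or the alkyl bromide.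

Step 12
Reactants: 20 tert-butyl (3R)-3-methyl-6-oxo-6-{(1R,2R)-1,3,3-trimethyl-2-[2-(2-methyl-1,3-dioxolan-2-yl)ethyl]cyclohexyl}hexanoate
Product: 21 (3R)-3-methyl-6-oxo-6-[(1R,2R)-1,3,3-trimethyl-2-(3-oxobutyl)cyclohexyl]hexanoic acid
Conditions: CF3CO2H, CH2Cl2, H2O, 0 → 25 °C
Reagents that add atoms: water (O)
Why: Acid cleaves the tert-butyl ester by loss of isobutene and the wet acid hydrolyses the dioxolane in the same operation; no stereocentre is α to a carbonyl with a hydrogen, so none can epimerise.

Step 13
Reactants: 21 (3R)-3-methyl-6-oxo-6-[(1R,2R)-1,3,3-trimethyl-2-(3-oxobutyl)cyclohexyl]hexanoic acid; 22 (R)-benzyl glycidyl ether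
Product: 23 (2S)-3-(benzyloxy)-2-hydroxypropyl (3R)-3-methyl-6-oxo-6-[(1R,2R)-1,3,3-trimethyl-2-(3-oxobutyl)cyclohexyl]hexanoate
Conditions: Bu4NBr (cat.), toluene, 90 °C
Reagents that add atoms: none
Why: The carboxylate opens the terminal epoxide at its unsubstituted CH2 (SN2), so the acyl group ends on the primary oxygen and the configured carbon is not touched.

Step 14
Reactants: 23 (2S)-3-(benzyloxy)-2-hydroxypropyl (3R)-3-methyl-6-oxo-6-[(1R,2R)-1,3,3-trimethyl-2-(3-oxobutyl)cyclohexyl]hexanoate
Product: 24 (2S)-2-acetoxy-3-(benzyloxy)propyl (3R)-3-methyl-6-oxo-6-[(1R,2R)-1,3,3-trimethyl-2-(3-oxobutyl)cyclohexyl]hexanoate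
Conditions: Ac2O, pyridine, DMAP (cat.), CH2Cl2, 0 °C
Reagents that add atoms: acetic anhydride (CC(=O)OC(C)=O)
Why: DMAP-catalysed acetylation of the secondary alcohol; no free hydroxyl remains, so acyl migration cannot occur at this stage.

Step 15
Reactants: 24 (2S)-2-acetoxy-3-(benzyloxy)propyl (3R)-3-methyl-6-oxo-6-[(1R,2R)-1,3,3-trimethyl-2-(3-oxobutyl)cyclohexyl]hexanoate
Product: 25 (2S)-2-acetoxy-3-hydroxypropyl (3R)-3-methyl-6-oxo-6-[(1R,2R)-1,3,3-trimethyl-2-(3-oxobutyl)cyclohexyl]hexanoate (CNP0287223.1)
Conditions: H2 (1 atm), Pd/C, EtOAc, 25 °C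
Reagents that add atoms: none
Why: Hydrogenolysis of the benzyl ether under neutral conditions frees the primary alcohol, aliphatic ketones and esters being inert, and the neutral medium should suppress migration of the acetyl group.

## Compound list

1 | (S)-(−)-limonene, (4S)-1-methyl-4-(prop-1-en-2-yl)cyclohex-1-ene | CC1=CC[C@H](CC1)C(C)=C | starting material
2 | 4-methyl-4-[(1S)-4-methylcyclohex-3-en-1-yl]pentanal | CC1=CC[C@H](CC1)C(C)(C)CCC=O | intermediate (not isolated)
3 | 4-methyl-4-[(1S)-4-methylcyclohex-3-en-1-yl]pentan-1-ol | CC1=CC[C@H](CC1)C(C)(C)CCCO | intermediate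
4 | (4S)-4-(5-bromo-2-methylpentan-2-yl)-1-methylcyclohex-1-ene | CC1=CC[C@H](CC1)C(C)(C)CCCBr | intermediate
5 | ozonide of 4: 4-(5-bromo-2-methylpentan-2-yl)-1-methyl-7,8,9-trioxabicyclo[4.2.1]nonane, side-chain centre as in 4 | CC12CC[C@@H](CC(O1)OO2)C(C)(C)CCCBr | intermediate (not isolated)
6 | (3S)-3-(5-bromo-2-methylpentan-2-yl)-6-oxoheptanal | O=CC[C@H](CCC(C)=O)C(C)(C)CCCBr | intermediate
7 | (3S)-3-(5-bromo-2-methylpentan-2-yl)-2-[(dimethylamino)methyl]-6-oxoheptanal (mixture at C-2) | CN(C)CC(C=O)[C@H](CCC(C)=O)C(C)(C)CCCBr | intermediate (not isolated)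
8 | (3R)-3-(5-bromo-2-methylpentan-2-yl)-2-methylidene-6-oxoheptanal | O=CC(=C)[C@H](CCC(C)=O)C(C)(C)CCCBr | intermediate
9 | (R)-(+)-citronellic acid, (3R)-3,7-dimethyloct-6-enoic acid | CC(C)=CCC[C@@H](C)CC(O)=O | starting material
10 | tert-butyl (3R)-3,7-dimethyloct-6-enoate | CC(C)=CCC[C@@H](C)CC(=O)OC(C)(C)C | intermediate
11 | tert-butyl (3R)-3-methyl-6-oxohexanoate | O=CCC[C@@H](C)CC(=O)OC(C)(C)C | intermediate (not isolated)
12 | (4R)-6-tert-butoxy-4-methyl-6-oxohexanoic acid | OC(=O)CC[C@@H](C)CC(=O)OC(C)(C)C | intermediate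
13 | acyl hypoiodite of 12, tert-butyl (3R)-6-(iodooxy)-3-methyl-6-oxohexanoate | IOC(=O)CC[C@@H](C)CC(=O)OC(C)(C)C | intermediate (not isolated)
14 | tert-butyl (3S)-5-iodo-3-methylpentanoate | ICC[C@@H](C)CC(=O)OC(C)(C)C | intermediate
15 | [(3S)-5-tert-butoxy-3-methyl-5-oxopentyl]zinc iodide | I[Zn]CC[C@@H](C)CC(=O)OC(C)(C)C | intermediate (not isolated)
16 | tert-butyl (3R,8R)-8-(5-bromo-2-methylpentan-2-yl)-6-hydroxy-3-methyl-7-methylidene-11-oxododecanoate (mixture at C-6) | CC(C)(C)OC(=O)C[C@H](C)CCC(O)C(=C)[C@H](CCC(C)=O)C(C)(C)CCCBr | intermediate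
17 | tert-butyl (3R,8R)-12-bromo-6-hydroxy-3,9,9-trimethyl-7-methylidene-8-[2-(2-methyl-1,3-dioxolan-2-yl)ethyl]dodecanoate (mixture at C-6) | CC(C)(C)OC(=O)C[C@H](C)CCC(O)C(=C)[C@H](CCC1(C)OCCO1)C(C)(C)CCCBr | intermediate
18 | tert-butyl (3R,8R)-12-bromo-3,9,9-trimethyl-7-methylidene-8-[2-(2-methyl-1,3-dioxolan-2-yl)ethyl]-6-oxododecanoate | CC(C)(C)OC(=O)C[C@H](C)CCC(=O)C(=C)[C@H](CCC1(C)OCCO1)C(C)(C)CCCBr | intermediate
19 | lithium enolate formed from 18 by hydride addition (C-6/C-7 enolate, 7-methyl) | CC(C)(C)OC(=O)C[C@H](C)CCC(O[Li])=C(C)[C@H](CCC1(C)OCCO1)C(C)(C)CCCBr | intermediate (not isolated)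
20 | tert-butyl (3R)-3-methyl-6-oxo-6-{(1R,2R)-1,3,3-trimethyl-2-[2-(2-methyl-1,3-dioxolan-2-yl)ethyl]cyclohexyl}hexanoate | CC1(OCCO1)CC[C@@H]2C(C)(C)CCC[C@@]2(C)C(=O)CC[C@@H](C)CC(=O)OC(C)(C)C | intermediate
21 | (3R)-3-methyl-6-oxo-6-[(1R,2R)-1,3,3-trimethyl-2-(3-oxobutyl)cyclohexyl]hexanoic acid | CC(=O)CC[C@@H]1C(C)(C)CCC[C@@]1(C)C(=O)CC[C@@H](C)CC(O)=O | intermediate
22 | (R)-benzyl glycidyl ether, (2R)-2-[(benzyloxy)methyl]oxirane | C1[C@H](COCc2ccccc2)O1 | starting material
23 | (2S)-3-(benzyloxy)-2-hydroxypropyl (3R)-3-methyl-6-oxo-6-[(1R,2R)-1,3,3-trimethyl-2-(3-oxobutyl)cyclohexyl]hexanoate | CC(=O)CC[C@@H]1C(C)(C)CCC[C@@]1(C)C(=O)CC[C@@H](C)CC(=O)OC[C@H](COCc1ccccc1)O | intermediate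
24 | (2S)-2-acetoxy-3-(benzyloxy)propyl (3R)-3-methyl-6-oxo-6-[(1R,2R)-1,3,3-trimethyl-2-(3-oxobutyl)cyclohexyl]hexanoate | CC(=O)CC[C@@H]1C(C)(C)CCC[C@@]1(C)C(=O)CC[C@@H](C)CC(=O)OC[C@H](COCc1ccccc1)OC(C)=O | intermediate
25 | (2S)-2-acetoxy-3-hydroxypropyl (3R)-3-methyl-6-oxo-6-[(1R,2R)-1,3,3-trimethyl-2-(3-oxobutyl)cyclohexyl]hexanoate (CNP0287223.1) | CC(=O)CC[C@@H]1C(C)(C)CCC[C@@]1(C)C(=O)CC[C@@H](C)CC(=O)OC[C@H](CO)OC(C)=O | target

## Step count and risks

Total step count: 15. Longest linear sequence: 12 (steps 1–4 and 8–15); the side-chain branch (steps 5–7) joins at step 8.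

Steps most likely to fail:

Step 11 (key step). What may go wrong: proton transfer from the CH2 side of ketone molecules to the hindered lithium enolate before ring closure, which would erase the regiochemical definition; slow SN2 at the fully substituted enolate carbon; or 1,2-reduction of the enone. The fallback sets out from 18 and returns at 20, and stores the enolate as an isolable silyl enol ether. Rhodium-catalysed 1,4-hydrosilylation of the enone (Et3SiH, RhCl(PPh3)3, THF, 50 °C) should give tert-butyl (3R,8R)-12-bromo-3,7,9,9-tetramethyl-8-[2-(2-methyl-1,3-dioxolan-2-yl)ethyl]-6-(triethylsilyloxy)dodec-6-enoate F1, which can be purified. Desilylation with anhydrous benzyltrimethylammonium fluoride (THF, 4 Å molecular sieves, 0 → 25 °C) then releases a metal-free ammonium enolate that should alkylate the tethered bromide to 20 under the same allylic-strain control.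

Step 1. What may go wrong: hydrogen-atom transfer to the ring alkene in competition with the isopropenyl group, 5-exo closure of the tertiary radical onto the ring alkene, and oligomerisation of acrolein. The fallback sets out from 1 and returns at 6, and masks the ring alkene before the radical step. mCPBA (CH2Cl2, 0 °C) should epoxidise the more electron-rich trisubstituted alkene to (4S)-1-methyl-4-(prop-1-en-2-yl)-7-oxabicyclo[4.1.0]heptane F2. The same HAT–Giese reaction and NaBH4 reduction would give 4-methyl-4-[(3S)-6-methyl-7-oxabicyclo[4.1.0]heptan-3-yl]pentan-1-ol F3, and Appel bromination would give (4S)-4-(5-bromo-2-methylpentan-2-yl)-1-methyl-7-oxabicyclo[4.1.0]heptane F4. Periodic acid (H5IO6, THF/H2O) then opens and cleaves the epoxide to 6, so that steps 2 and 3 are not needed.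

Step 8. What may go wrong: sluggish 1,2-addition of the alkylzinc to the α-branched enal, with conjugate addition or oligomerisation of the enal taking over. The fallback sets out from 8 and returns at 18, and makes the bond by acyl substitution instead of carbonyl addition. Pinnick oxidation (NaClO2, NaH2PO4, 2-methylbut-2-ene, t-BuOH/H2O) should give (3R)-3-(5-bromo-2-methylpentan-2-yl)-2-methylidene-6-oxoheptanoic acid F5. 1-Chloro-N,N,2-trimethylprop-1-en-1-amine (CH2Cl2, 0 °C) converts it under neutral conditions into (3R)-3-(5-bromo-2-methylpentan-2-yl)-2-methylidene-6-oxoheptanoyl chloride F6. Negishi acylation with alkylzinc 15 (Pd(PPh3)4 cat., THF) would give tert-butyl (3R,8R)-8-(5-bromo-2-methylpentan-2-yl)-3-methyl-7-methylidene-6,11-dioxododecanoate F7. The saturated methyl ketone of F7 is then ketalised in preference to the cross-conjugated enone (1,2-bis(trimethylsilyloxy)ethane, Me3SiOTf cat., CH2Cl2, −78 °C) to give 18, so that steps 9 and 10 are not needed.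

Further compounds
F1 | step 11 | tert-butyl (3R,8R)-12-bromo-3,7,9,9-tetramethyl-8-[2-(2-methyl-1,3-dioxolan-2-yl)ethyl]-6-(triethylsilyloxy)dodec-6-enoate | CC[Si](CC)(CC)OC(CC[C@@H](C)CC(=O)OC(C)(C)C)=C(C)[C@H](CCC1(C)OCCO1)C(C)(C)CCCBr
F2 | step 1 | (4S)-1-methyl-4-(prop-1-en-2-yl)-7-oxabicyclo[4.1.0]heptane (epoxide isomers) | CC12OC1C[C@H](CC2)C(C)=C
F3 | step 1 | 4-methyl-4-[(3S)-6-methyl-7-oxabicyclo[4.1.0]heptan-3-yl]pentan-1-ol | CC12OC1C[C@H](CC2)C(C)(C)CCCO
F4 | step 1 | (4S)-4-(5-bromo-2-methylpentan-2-yl)-1-methyl-7-oxabicyclo[4.1.0]heptane | CC12OC1C[C@H](CC2)C(C)(C)CCCBr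
F5 | step 8 | (3R)-3-(5-bromo-2-methylpentan-2-yl)-2-methylidene-6-oxoheptanoic acid | OC(=O)C(=C)[C@H](CCC(C)=O)C(C)(C)CCCBr
F6 | step 8 | (3R)-3-(5-bromo-2-methylpentan-2-yl)-2-methylidene-6-oxoheptanoyl chloride | ClC(=O)C(=C)[C@H](CCC(C)=O)C(C)(C)CCCBr
F7 | step 8 | tert-butyl (3R,8R)-8-(5-bromo-2-methylpentan-2-yl)-3-methyl-7-methylidene-6,11-dioxododecanoate | CC(C)(C)OC(=O)C[C@H](C)CCC(=O)C(=C)[C@H](CCC(C)=O)C(C)(C)CCCBr
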